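## Structural features

The target (34) is a 5,7,3′,4′-tetrahydroxyflavone: the benzopyranone of rings A and C carries the catechol ring B at C2, and C6 of ring A is joined through one methylene carbon to a monoterpenoid cyclohexane. That cyclohexane holds a gem-dimethyl quaternary carbon, an exocyclic methylene and a secondary allylic alcohol. Its two stereocentres, the ring methine that bears the benzylic CH2 (S) and the carbinol carbon (S), stand 1,3 to each other across the methylene-bearing sp2 carbon and are trans; the methine is wedged between that sp2 carbon and the quaternary carbon. The fragile parts are the allylic alcohol with its 1,1-disubstituted alkene (acid can ionise it, move the double bond or add the neighbouring 5- or 7-hydroxyl to it), the catechol (air-sensitive as its phenoxide) and the two ring-A hydroxyls ortho to the side chain, either of which could close ring C and give the 8- instead of the 6-substituted flavone. The real difficulties are three: a C–C bond at a neopentyl-type methine with absolute control, the trans 1,3-relation of carbinol and methine, and a ring A in which only the oxygen para to the side chain is free to become O1. Ring A is a 2-alkylphloroglucinol: C6 lies between oxygenated C5 and C7, and the third oxygen sits para at C8a. The key step uses exactly this: a ketene–ynol ether benzannulation takes C6 and C5 from the ynol ether and C7, C4a, C8a and C8 from a 3-oxygenated vinylketene, so the side chain, the 1,3,5-oxygen pattern and three differently substituted oxygens arise together.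

## Logic of the disconnections

34 from 33: only Si–O bonds are cut. All five silyl ethers fall to fluoride in one operation, so the polyphenol and the free allylic alcohol exist only at the very end. The forward step must be neither acidic nor strongly basic.

33 from 31: the O1–C2 bond of ring C is cut. Closing ring C from an alkynyl ketone needs no acid, and in 31 the only free ortho oxygen is the one para to the side chain, so only the 6-substituted flavone can form. The demand is six- instead of five-membered closure, met by passing through 32.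

31 from 25 and 28 (through 30): the C3–C4 bond is cut, which divides the molecule into a ring-A aldehyde and a ring-B alkyne of similar size. The forward steps are addition of 29 to a hindered hydroxy aldehyde and oxidation of a benzylic propargylic alcohol beside a free phenol. 28 goes back through 27 to 26 by silylation and one-carbon homologation.

25 from 23, 22 and 21: the C4a–C4 bond is cut (formyl group). 23 has a mirror plane through C6 and the para oxygen, so either ortho position gives 25. To leave only that oxygen free, the hydroxyl of 21 is silylated (22) and the one unhindered aryl TBS ether is removed (23). The demand is selective desilylation among four silyl ethers.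

21 from 14 and 16: three ring-A bonds are cut at once (C6–C7, C4a–C5, C7–C8). Ring A is reduced to an alkyne terminus on the terpenoid and a four-carbon partner; regiochemistry follows from polarity, and the three oxygens emerge as free hydroxyl, TIPS ether and TBS ether. No benzylic cation or electrophile is ever placed next to the terpenoid alkene. The demand is that 16 opens thermally to 17 and is intercepted by 14 before it decomposes. 16 is the O-silyl derivative of 15.

14 from 11, 10, 9 and 7: the C–O bond of the ynol ether is cut (acetylide oxidation), then the alkyne C–C bond (one-carbon homologation of 10), then the oxygen of 9 (from a vinyl group). Vinyl is the smallest two-carbon unit that a conjugate addition can place on the hindered carbon. The demand is hydroboration of the vinyl group in the presence of the exocyclic methylene.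

7 from 5, 4 and 3: the exocyclic C=C is traced to an aminomethyl group (Cope elimination through 6) and the carbinol C–H to the ketone of 3. On a 2-methylenecyclohexanone both chair conformers are expected to lead hydride to the cis alcohol; in 3, with both substituents equatorial, a bulky hydride should give the axial alcohol, which is trans to the vinyl group. The aminomethyl group thus serves twice: as conformational anchor for the reduction and as precursor of the methylene. The demand is an elimination that leaves the carbinol untouched.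

3 from 1: the C3–vinyl and C2–CH2N bonds are cut, back to the achiral enone. A catalytic asymmetric conjugate addition sets the methine stereocentre, and enolate 2 is trapped regiospecifically. The demand is enantioselective vinyl transfer to a β-carbon next to a quaternary centre.

## Other disconnections considered

Alternative 1: The cut is between the ring methine and the benzylic carbon, together with the bond to the exocyclic methylene carbon. In the forward step Cu(OTf)2 (divalent copper precatalyst) and a chiral phosphoramidite would add the benzylic zinc reagent A1 to C3 of 1; the zinc enolate would be aminomethylated at C2 with N,N-dimethylmethyleneiminium iodide and eliminated to enone A2.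
- In its favour: the complete, already differentiated phloroglucinol arrives in one operation. The chosen plan needs steps 5–8 and 10–12 to reach a comparable stage, so on convergence and step economy this alternative is the better.
- Against it: copper–phosphoramidite conjugate additions are established for dialkylzincs, not for benzylic zinc halides, which transfer poorly. A1 is a very bulky, electron-rich 2,6-dioxygenated benzyl nucleophile prone to homocoupling, and the acceptor carbon is neopentyl-like, so neither rate nor enantioselectivity can be assumed.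
- Structure: A2 still holds the ketone beside the methylene, so the trans carbinol would have to come from a reduction expected to favour the cis alcohol. The chosen plan avoids this by reducing before the methylene exists.
- Mechanism: the tandem conjugate addition–Mannich logic is the same as in step 1 of the chosen plan, and on that point the two are equal; the chosen plan only asks it of a small vinyl group.

Alternative 2: The cut is the ring bond between the gem-dimethyl carbon and the methine. A squalene–hopene cyclase variant (a protonation-initiated class two terpene cyclase) would protonate the terminal alkene of geranyl arene A3; the inner alkene attacks the tertiary cation, and loss of a methyl proton gives A4.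
- In its favour: ring and methine stereocentre form in one catalytic step from an achiral precursor. Absolute control by an enzyme could equal or exceed ligand control in step 1, and the route to the carbon skeleton is the shortest of all; on these points it is the better.
- Against it: A4 has no ring hydroxyl. It would have to be introduced late by allylic oxidation (for example SeO2) next to the methylene, with regio- and trans-stereocontrol, in the presence of an electron-rich phenol and two allyl ethers that are themselves allylic.
- Against it: the cyclase must stop at the monocycle and lose the proton from the methyl group. A phloroglucinol beside the cation invites capture by the arene or an oxygen, and the variant must be found by screening, which cannot be planned on paper.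
- Comparison: this route builds the terpenoid ring onto the arene by cationic chemistry; the chosen plan builds the arene onto the terpenoid by neutral pericyclic chemistry and sets both stereocentres with ordinary reagents. Step economy would favour the alternative only if the oxidation problem were solved.

Alternative 3: The cuts are C7–C8 and C5–C6 of ring A, with rings C and B preformed. The lithium dienolate at the 2-methyl group of pyranone ester A5 would be acylated by Weinreb amide A6 (C7–C8). Further base would let the α-carbon of the new ketone attack the ester (C5–C6); enolisation then gives A7.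
- In its favour: O1 is in place before ring A exists, so the 6- versus 8-alkyl question cannot arise and no phenol has to be differentiated; on this point it is the better. A7 needs only deprotection, whereas the chosen plan spends steps 11–19 after ring A is made, so the late-stage step economy is also better.
- Equal point: A6 would come from 10 by homologation, so the terpenoid chemistry and its stereocontrol are the same.
- Against it: base may add to the 4-pyranone or open it instead of deprotonating the methyl group. The ring closure needs the enolate at the more hindered α-carbon, while the more acidic position lies between the ketone and the pyranone. The catechol SEM ethers need forcing fluoride or acid, which is harder on the allylic alcohol than silyl ether cleavage.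
- Comparison: both plans build ring A from a terpenoid carbonyl derivative. The alternative does so by two anionic Claisen-type condensations; the chosen plan does so under neutral thermal conditions that the terpenoid tolerates without question.

Key step: step 10

Remarks on the chemistry:
- TBS = tert-butyl(dimethyl)silyl; TIPS = tri(propan-2-yl)silyl; TBSO and TIPSO are the corresponding silyloxy groups.
- Ter = (1S,5S)-5-(TBSO)-2,2-dimethyl-6-methylidenecyclohexyl, attached through C1 (the ring methine).
- Flavone numbering is used for ring A from 21 onwards.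
- Assumption: the ligand antipode that gives the (R)-enolate 2 in step 1 is identified in a trial with both antipodes.
- Assumption: 30 forms as both carbinol epimers, which converge in step 17.

## Route

Step 1
Reactants: 1 4,4-dimethylcyclohex-2-en-1-one
Product: 3 (2S,3R)-2-[(dimethylamino)methyl]-3-ethenyl-4,4-dimethylcyclohexan-1-one, via aluminium enolate 2 (not isolated)
Conditions: CH2=CHMgBr, Me2AlCl, Et2O, 0 °C; Cu(O2CC4H3S) (monovalent copper thiophene-2-carboxylate, 5 mol %), binaphthol-derived phosphoramidite (10 mol %), Et2O, −30 °C; then Me2N=CH2+ I−, THF, −30 °C → rt; aq. KNaC4H4O6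
Reagents that add atoms: dimethyl(vinyl)aluminium, C=C[Al](C)C; N,N-dimethylmethyleneiminium iodide, C[N+](C)=C.[I-]
Why: Copper-catalysed asymmetric conjugate addition of an alkenylalane (the sp2 group transfers in preference to methyl) sets the methine stereocentre under ligand control; the regiodefined enolate 2 is then aminomethylated anti to the new vinyl group (tandem conjugate addition–Mannich reaction), giving the trans product, which is also the more stable epimer.

Step 2
Reactants: 3 (2S,3R)-2-[(dimethylamino)methyl]-3-ethenyl-4,4-dimethylcyclohexan-1-one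
Product: 4 (1S,2S,3R)-2-[(dimethylamino)methyl]-3-ethenyl-4,4-dimethylcyclohexan-1-ol
Conditions: LiBH(s-Bu)3, THF, −78 °C; MeOH; acid–base extraction
Reagents that add atoms: none
Why: Substrate-controlled ketone reduction: in the chair of 3 both ring substituents are equatorial (the alternative chair has a syn-diaxial clash with a ring methyl), and the bulky hydride attacks along the equatorial trajectory to give the axial alcohol, cis to the aminomethyl group and therefore trans to the vinyl group as the target requires.

Step 3
Reactants: 4 (1S,2S,3R)-2-[(dimethylamino)methyl]-3-ethenyl-4,4-dimethylcyclohexan-1-ol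
Product: 5 1-[(1S,2R,6S)-6-(TBSO)-2-ethenyl-3,3-dimethylcyclohexyl]-N,N-dimethylmethanamine
Conditions: TBSOTf, 2,6-lutidine, CH2Cl2, 0 °C → rt
Reagents that add atoms: tert-butyldimethylsilyl trifluoromethanesulfonate, CC(C)(C)[Si](C)(C)OS(=O)(=O)C(F)(F)F
Why: A silyl triflate with a hindered pyridine base silylates the axial secondary alcohol while the tertiary amine is not consumed; standard silyl ether formation, done before N-oxidation so that no hydroxyl hydrogen-bonds to the N-oxide and slows the elimination.

Step 4
Reactants: 5 1-[(1S,2R,6S)-6-(TBSO)-2-ethenyl-3,3-dimethylcyclohexyl]-N,N-dimethylmethanamine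
Product: 7 tert-butyl{[(1S,3S)-3-ethenyl-4,4-dimethyl-2-methylidenecyclohexyl]oxy}dimethylsilane, via amine N-oxide 6 (not isolated)
Conditions: mCPBA (1.05 equiv), CH2Cl2, −20 °C; basic Al2O3 filtration; toluene, 100 °C
Reagents that add atoms: none
Why: The tertiary amine is oxidised far faster than the monosubstituted alkene, and the Cope elimination (syn, five-membered cyclic transition state) can only remove the ring hydrogen β to nitrogen, so the exocyclic methylene forms regiospecifically under neutral conditions with both remaining stereocentres untouched.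

Step 5
Reactants: 7 tert-butyl{[(1S,3S)-3-ethenyl-4,4-dimethyl-2-methylidenecyclohexyl]oxy}dimethylsilane
Product: 9 2-Ter-ethan-1-ol, via trialkylborane 8 (not isolated)
Conditions: (Sia)2BH [BH3·SMe2, 2-methylbut-2-ene], THF, 0 °C → rt; then NaOH, H2O2, 0 °C
Reagents that add atoms: hydrogen peroxide, OO
Why: Anti-Markovnikov hydroboration–oxidation; the hindered dialkylborane reacts much faster with a monosubstituted vinyl group than with a 1,1-disubstituted alkene, and the exocyclic methylene is further shielded by substituents on both neighbouring ring carbons.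

Step 6
Reactants: 9 2-Ter-ethan-1-ol
Product: 10 2-Ter-acetaldehyde
Conditions: Dess–Martin periodinane, NaHCO3, CH2Cl2, 0 °C → rt
Reagents that add atoms: none
Why: Buffered hypervalent-iodine oxidation of a primary alcohol to the aldehyde without over-oxidation and without acid that could trigger a carbonyl-ene reaction with the nearby alkene; the α-carbon is a CH2, so nothing can epimerise.

Step 7
Reactants: 10 2-Ter-acetaldehyde
Product: 11 3-Ter-prop-1-yne
Conditions: dimethyl (1-diazo-2-oxopropyl)phosphonate, K2CO3, MeOH, 0 °C → rt
Reagents that add atoms: dimethyl (1-diazo-2-oxopropyl)phosphonate, COP(=O)(OC)C(=[N+]=[N-])C(C)=O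
Why: Seyferth–Gilbert homologation with the Ohira–Bestmann reagent converts an enolisable aldehyde into the terminal alkyne with one added carbon under mild carbonate conditions that the alkyl silyl ether tolerates.

Step 8
Reactants: 11 3-Ter-prop-1-yne
Product: 14 tri(propan-2-yl)[(3-Ter-prop-1-yn-1-yl)oxy]silane, via lithium acetylide 12 (not isolated), via lithium ynolate 13 (not isolated)
Conditions: n-BuLi, THF, −78 °C; t-BuOOLi [t-BuOOH, LiN(SiMe3)2], −78 → 0 °C; TIPSOTf, −78 °C → rt
Reagents that add atoms: lithium tert-butyl peroxide, CC(C)(C)OO[Li]; triisopropylsilyl trifluoromethanesulfonate, CC(C)[Si](C(C)C)(C(C)C)OS(=O)(=O)C(F)(F)F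
Why: The acetylide attacks the electrophilic oxygen of the lithium peroxide to give ynolate 13, which the bulky silyl triflate captures on oxygen; this is the known acetylide-oxidation route to triisopropylsilyl ynol ethers and is compatible with alkenes and silyl ethers.

Step 9
Reactants: 15 cyclobutane-1,3-dione
Product: 16 3-(TBSO)cyclobut-2-en-1-one
Conditions: TBSCl, Et3N, CH2Cl2, 0 °C; filtration; short-path distillation
Reagents that add atoms: tert-butyldimethylsilyl chloride, CC(C)(C)[Si](C)(C)Cl
Why: O-silylation of the enol form of the dione (a vinylogous acid) gives the vinylogous silyl ester, which is kept strictly anhydrous.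

Step 10
Reactants: 14 tri(propan-2-yl)[(3-Ter-prop-1-yn-1-yl)oxy]silane; 16 3-(TBSO)cyclobut-2-en-1-one
Product: 21 5-(TBSO)-2-(Ter-methyl)-3-(TIPSO)phenol, via vinylketene 17 (not isolated), via alkenylcyclobutenone 18 (not isolated), via dienylketene 19 (not isolated), via cyclohexadienone 20 (not isolated)
Conditions: 16 (1.5 equiv, in portions), degassed toluene, 80 °C then 110 °C, sealed tube
Reagents that add atoms: none
Why: On heating, 16 undergoes 4π electrocyclic ring opening to the silyloxy vinylketene 17, whose electrophilic ketene carbon bonds to the nucleophilic alkyl-bearing carbon of ynol ether 14 while the ketene α-carbon bonds to the oxygen-bearing alkyne carbon ([2+2] cycloaddition, forming C6–C7 and C4a–C5) to give the 4-alkenylcyclobut-2-enone 18. A second 4π opening gives dienylketene 19, which closes ring A by thermal disrotatory 6π electrocyclisation (C7–C8) to cyclohexadienone 20, and enolisation gives phenol 21. The closest known reaction type is the Danheiser benzannulation of cyclobutenones with trialkylsilyl ynol ethers to resorcinol monosilyl ethers; the 3-silyloxy substituent is an untried member of that class, expected to behave because alkoxy-substituted cyclobutenones are known to react through vinylketenes on heating. No stereocentre is formed, and the two existing ones are remote and cannot epimerise under neutral thermal conditions. Regioselectivity comes from the polarity match in the [2+2] step, which puts the side chain between the new hydroxyl and the TIPS ether and the TBS ether para to it; chemoselectivity is expected because the isolated 1,1-disubstituted alkene and the silyl ethers of 14 do not react with ketenes at this temperature; portionwise addition of 16 keeps 17 dilute so that it is intercepted by 14 before it oligomerises.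

Step 11
Reactants: 21 5-(TBSO)-2-(Ter-methyl)-3-(TIPSO)phenol
Product: 22 1-(TBSO)-4-(Ter-methyl)-3,5-bis(TIPSO)benzene
Conditions: TIPSOTf, 2,6-lutidine, CH2Cl2, 0 °C → rt
Reagents that add atoms: triisopropylsilyl trifluoromethanesulfonate, CC(C)[Si](C(C)C)(C(C)C)OS(=O)(=O)C(F)(F)F
Why: Silyl triflate silylation of a phenol with one ortho substituent; it makes the two oxygens ortho to the side chain identical, so ring A becomes symmetrical and only the para oxygen differs.

Step 12
Reactants: 22 1-(TBSO)-4-(Ter-methyl)-3,5-bis(TIPSO)benzene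
Product: 23 4-(Ter-methyl)-3,5-bis(TIPSO)phenol
Conditions: Cs2CO3 (0.5 equiv), DMF–H2O (10:1), rt
Reagents that add atoms: none
Why: Chemoselective base-mediated cleavage of a phenolic silyl ether: the aryl TBS ether flanked by two hydrogens reacts fastest, the aryl TIPS ethers are bulkier and each has an ortho substituent, and the alkyl TBS ether is inert to carbonate.

Step 13
Reactants: 23 4-(Ter-methyl)-3,5-bis(TIPSO)phenol
Product: 25 6-hydroxy-3-(Ter-methyl)-2,4-bis(TIPSO)benzaldehyde, via hydroxymethylphenol 24 (not isolated)
Conditions: MgCl2, Et3N, (CH2O)n, THF, 65 °C; aq. NH4Cl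
Reagents that add atoms: paraformaldehyde (as formaldehyde), C=O
Why: Magnesium phenoxide-directed ortho-formylation (Casnati–Skattebøl): coordinated formaldehyde is delivered to the ortho carbon and the hydroxymethyl intermediate 24 is oxidised by a second formaldehyde through hydride transfer; 23 is symmetrical, so both ortho positions give the same aldehyde.

Step 14
Reactants: 26 3,4-dihydroxybenzaldehyde
Product: 27 3,4-bis(TIPSO)benzaldehyde
Conditions: TIPSOTf (2.4 equiv), 2,6-lutidine, CH2Cl2, 0 °C → rt
Reagents that add atoms: triisopropylsilyl trifluoromethanesulfonate, CC(C)[Si](C(C)C)(C(C)C)OS(=O)(=O)C(F)(F)F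
Why: Exhaustive silylation of the catechol with the reactive triflate; TIPS ethers withstand the organolithium, amine and oxidant of the later steps and leave with the other silyl groups in step 19.

Step 15
Reactants: 27 3,4-bis(TIPSO)benzaldehyde
Product: 28 4-ethynyl-1,2-bis(TIPSO)benzene
Conditions: Me3SiCHN2, LiN(i-Pr)2, THF, −78 °C → rt
Reagents that add atoms: (trimethylsilyl)diazomethane, C[Si](C)(C)C=[N+]=[N-]
Why: Colvin rearrangement: the lithiated silyldiazomethane adds to the non-enolisable aldehyde, loss of silanolate and nitrogen gives an alkylidene carbene, and a 1,2-shift gives the terminal alkyne under aprotic conditions that spare aryl silyl ethers.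

Step 16
Reactants: 25 6-hydroxy-3-(Ter-methyl)-2,4-bis(TIPSO)benzaldehyde; 28 4-ethynyl-1,2-bis(TIPSO)benzene
Product: 30 2-{3-[3,4-bis(TIPSO)phenyl]-1-hydroxyprop-2-yn-1-yl}-4-(Ter-methyl)-3,5-bis(TIPSO)phenol, via lithium arylacetylide 29 (not isolated)
Conditions: 28 (2.6 equiv), n-BuLi (2.5 equiv), THF, −78 °C; then 25, −78 → 0 °C; pH 7 buffer
Reagents that add atoms: none
Why: 1,2-Addition of an alkynyllithium to a salicylaldehyde: the first equivalent of 29 deprotonates the phenol and the excess adds to the aldehyde; the new carbinol centre forms without control and is removed in step 17.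

Step 17
Reactants: 30 2-{3-[3,4-bis(TIPSO)phenyl]-1-hydroxyprop-2-yn-1-yl}-4-(Ter-methyl)-3,5-bis(TIPSO)phenol
Product: 31 3-[3,4-bis(TIPSO)phenyl]-1-[6-hydroxy-3-(Ter-methyl)-2,4-bis(TIPSO)phenyl]prop-2-yn-1-one
Conditions: activated MnO2 (excess), CH2Cl2, rt
Reagents that add atoms: none
Why: Activated MnO2 oxidises the benzylic–propargylic alcohol selectively under neutral heterogeneous conditions and leaves the hydrogen-bonded phenol, the silyl ethers and the alkene alone.

Step 18
Reactants: 31 3-[3,4-bis(TIPSO)phenyl]-1-[6-hydroxy-3-(Ter-methyl)-2,4-bis(TIPSO)phenyl]prop-2-yn-1-one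
Product: 33 2-[3,4-bis(TIPSO)phenyl]-6-(Ter-methyl)-5,7-bis(TIPSO)-4H-chromen-4-one, via enaminone 32 (not isolated)
Conditions: Et2NH (5 equiv), EtOH, rt → 50 °C
Reagents that add atoms: none
Why: Conjugate addition of the secondary amine to the ynone gives enaminone 32, and the ortho phenol then displaces the amine by addition–elimination, which enforces six-membered closure to the 4-pyranone instead of five-membered aurone formation; the only free ortho oxygen is the one para to the side chain, so the 6-substituted flavone results.

Step 19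
Reactants: 33 2-[3,4-bis(TIPSO)phenyl]-6-(Ter-methyl)-5,7-bis(TIPSO)-4H-chromen-4-one
Product: 34 2-(3,4-dihydroxyphenyl)-5,7-dihydroxy-6-{[(1S,5S)-5-hydroxy-2,2-dimethyl-6-methylidenecyclohexyl]methyl}-4H-chromen-4-one
Conditions: Bu4NF, AcOH (1:1, excess), THF, 0 °C → rt, argon; pH 6 buffer
Reagents that add atoms: none
Why: Buffered fluoride desilylation removes the four aryl TIPS ethers and the allylic TBS ether without acid that could move the exocyclic alkene or add a phenol to it and without a strongly basic phenoxide medium that could oxidise the catechol.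

## Compound list

1 | 4,4-dimethylcyclohex-2-en-1-one | O=C1C=CC(C)(C)CC1 | starting material
2 | dimethylaluminium (3R)-3-ethenyl-4,4-dimethylcyclohex-1-en-1-olate | C=C[C@@H]1C=C(O[Al](C)C)CCC1(C)C | intermediate
3 | (2S,3R)-2-[(dimethylamino)methyl]-3-ethenyl-4,4-dimethylcyclohexan-1-one | CN(C)C[C@@H]1[C@@H](C=C)C(C)(C)CCC1=O | intermediate
4 | (1S,2S,3R)-2-[(dimethylamino)methyl]-3-ethenyl-4,4-dimethylcyclohexan-1-ol | CN(C)C[C@@H]1[C@@H](C=C)C(C)(C)CC[C@@H]1O | intermediate
5 | 1-[(1S,2R,6S)-6-(TBSO)-2-ethenyl-3,3-dimethylcyclohexyl]-N,N-dimethylmethanamine | CN(C)C[C@@H]1[C@@H](C=C)C(C)(C)CC[C@@H]1O[Si](C)(C)C(C)(C)C | intermediate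
6 | N-oxide of 5 | C[N+](C)([O-])C[C@@H]1[C@@H](C=C)C(C)(C)CC[C@@H]1O[Si](C)(C)C(C)(C)C | intermediate
7 | tert-butyl{[(1S,3S)-3-ethenyl-4,4-dimethyl-2-methylidenecyclohexyl]oxy}dimethylsilane | C=C1[C@@H](C=C)C(C)(C)CC[C@@H]1O[Si](C)(C)C(C)(C)C | intermediate
8 | (2-Ter-ethyl)bis(3-methylbutan-2-yl)borane | C=C1[C@@H](CCB(C(C)C(C)C)C(C)C(C)C)C(C)(C)CC[C@@H]1O[Si](C)(C)C(C)(C)C | intermediate
9 | 2-Ter-ethan-1-ol | C=C1[C@@H](CCO)C(C)(C)CC[C@@H]1O[Si](C)(C)C(C)(C)C | intermediate
10 | 2-Ter-acetaldehyde | C=C1[C@@H](CC=O)C(C)(C)CC[C@@H]1O[Si](C)(C)C(C)(C)C | intermediate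
11 | 3-Ter-prop-1-yne | C=C1[C@@H](CC#C)C(C)(C)CC[C@@H]1O[Si](C)(C)C(C)(C)C | intermediate
12 | lithium 3-Ter-prop-1-yn-1-ide | C=C1[C@@H](CC#C[Li])C(C)(C)CC[C@@H]1O[Si](C)(C)C(C)(C)C | intermediate
13 | lithium 3-Ter-prop-1-yn-1-olate | C=C1[C@@H](CC#CO[Li])C(C)(C)CC[C@@H]1O[Si](C)(C)C(C)(C)C | intermediate
14 | tri(propan-2-yl)[(3-Ter-prop-1-yn-1-yl)oxy]silane | C=C1[C@@H](CC#CO[Si](C(C)C)(C(C)C)C(C)C)C(C)(C)CC[C@@H]1O[Si](C)(C)C(C)(C)C | intermediate
15 | cyclobutane-1,3-dione | O=C1CC(=O)C1 | starting material
16 | 3-(TBSO)cyclobut-2-en-1-one | O=C1C=C(O[Si](C)(C)C(C)(C)C)C1 | intermediate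
17 | 3-(TBSO)buta-1,3-dien-1-one | O=C=CC(=C)O[Si](C)(C)C(C)(C)C | intermediate
18 | 4-[1-(TBSO)ethenyl]-2-(Ter-methyl)-3-(TIPSO)cyclobut-2-en-1-one (both epimers at C4) | C=C(O[Si](C)(C)C(C)(C)C)C1C(=O)C(C[C@@H]2C(=C)[C@@H](O[Si](C)(C)C(C)(C)C)CCC2(C)C)=C1O[Si](C(C)C)(C(C)C)C(C)C | intermediate
19 | (3E)-5-(TBSO)-2-(Ter-methyl)-3-(TIPSO)hexa-1,3,5-trien-1-one | O=C=C(C[C@@H]1C(=C)[C@@H](O[Si](C)(C)C(C)(C)C)CCC1(C)C)/C(O[Si](C(C)C)(C(C)C)C(C)C)=C\C(=C)O[Si](C)(C)C(C)(C)C | intermediate
20 | 5-(TBSO)-2-(Ter-methyl)-3-(TIPSO)cyclohexa-2,4-dien-1-one | O=C1CC(O[Si](C)(C)C(C)(C)C)=CC(O[Si](C(C)C)(C(C)C)C(C)C)=C1C[C@@H]2C(=C)[C@@H](O[Si](C)(C)C(C)(C)C)CCC2(C)C | intermediate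
21 | 5-(TBSO)-2-(Ter-methyl)-3-(TIPSO)phenol | C=C1[C@@H](Cc2c(O)cc(O[Si](C)(C)C(C)(C)C)cc2O[Si](C(C)C)(C(C)C)C(C)C)C(C)(C)CC[C@@H]1O[Si](C)(C)C(C)(C)C | intermediate
22 | 1-(TBSO)-4-(Ter-methyl)-3,5-bis(TIPSO)benzene | C=C1[C@@H](Cc2c(O[Si](C(C)C)(C(C)C)C(C)C)cc(O[Si](C)(C)C(C)(C)C)cc2O[Si](C(C)C)(C(C)C)C(C)C)C(C)(C)CC[C@@H]1O[Si](C)(C)C(C)(C)C | intermediate
23 | 4-(Ter-methyl)-3,5-bis(TIPSO)phenol | C=C1[C@@H](Cc2c(O[Si](C(C)C)(C(C)C)C(C)C)cc(O)cc2O[Si](C(C)C)(C(C)C)C(C)C)C(C)(C)CC[C@@H]1O[Si](C)(C)C(C)(C)C | intermediate
24 | 2-(hydroxymethyl)-4-(Ter-methyl)-3,5-bis(TIPSO)phenol | C=C1[C@@H](Cc2c(O[Si](C(C)C)(C(C)C)C(C)C)cc(O)c(CO)c2O[Si](C(C)C)(C(C)C)C(C)C)C(C)(C)CC[C@@H]1O[Si](C)(C)C(C)(C)C | intermediate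
25 | 6-hydroxy-3-(Ter-methyl)-2,4-bis(TIPSO)benzaldehyde | C=C1[C@@H](Cc2c(O[Si](C(C)C)(C(C)C)C(C)C)cc(O)c(C=O)c2O[Si](C(C)C)(C(C)C)C(C)C)C(C)(C)CC[C@@H]1O[Si](C)(C)C(C)(C)C | intermediate
26 | 3,4-dihydroxybenzaldehyde | O=Cc1ccc(O)c(O)c1 | starting material
27 | 3,4-bis(TIPSO)benzaldehyde | O=Cc1ccc(O[Si](C(C)C)(C(C)C)C(C)C)c(O[Si](C(C)C)(C(C)C)C(C)C)c1 | intermediate
28 | 4-ethynyl-1,2-bis(TIPSO)benzene | C#Cc1ccc(O[Si](C(C)C)(C(C)C)C(C)C)c(O[Si](C(C)C)(C(C)C)C(C)C)c1 | intermediate
29 | lithium [3,4-bis(TIPSO)phenyl]ethynide | [Li]C#Cc1ccc(O[Si](C(C)C)(C(C)C)C(C)C)c(O[Si](C(C)C)(C(C)C)C(C)C)c1 | intermediate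
30 | 2-{3-[3,4-bis(TIPSO)phenyl]-1-hydroxyprop-2-yn-1-yl}-4-(Ter-methyl)-3,5-bis(TIPSO)phenol (both carbinol epimers) | C=C1[C@@H](Cc2c(O[Si](C(C)C)(C(C)C)C(C)C)cc(O)c(C(O)C#Cc3ccc(O[Si](C(C)C)(C(C)C)C(C)C)c(O[Si](C(C)C)(C(C)C)C(C)C)c3)c2O[Si](C(C)C)(C(C)C)C(C)C)C(C)(C)CC[C@@H]1O[Si](C)(C)C(C)(C)C | intermediate
31 | 3-[3,4-bis(TIPSO)phenyl]-1-[6-hydroxy-3-(Ter-methyl)-2,4-bis(TIPSO)phenyl]prop-2-yn-1-one | C=C1[C@@H](Cc2c(O[Si](C(C)C)(C(C)C)C(C)C)cc(O)c(C(=O)C#Cc3ccc(O[Si](C(C)C)(C(C)C)C(C)C)c(O[Si](C(C)C)(C(C)C)C(C)C)c3)c2O[Si](C(C)C)(C(C)C)C(C)C)C(C)(C)CC[C@@H]1O[Si](C)(C)C(C)(C)C | intermediate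
32 | 3-[3,4-bis(TIPSO)phenyl]-3-(diethylamino)-1-[6-hydroxy-3-(Ter-methyl)-2,4-bis(TIPSO)phenyl]prop-2-en-1-one | C=C1[C@@H](Cc2c(O[Si](C(C)C)(C(C)C)C(C)C)cc(O)c(C(=O)C=C(N(CC)CC)c3ccc(O[Si](C(C)C)(C(C)C)C(C)C)c(O[Si](C(C)C)(C(C)C)C(C)C)c3)c2O[Si](C(C)C)(C(C)C)C(C)C)C(C)(C)CC[C@@H]1O[Si](C)(C)C(C)(C)C | intermediate
33 | 2-[3,4-bis(TIPSO)phenyl]-6-(Ter-methyl)-5,7-bis(TIPSO)-4H-chromen-4-one | C=C1[C@@H](Cc2c(O[Si](C(C)C)(C(C)C)C(C)C)cc3oc(-c4ccc(O[Si](C(C)C)(C(C)C)C(C)C)c(O[Si](C(C)C)(C(C)C)C(C)C)c4)cc(=O)c3c2O[Si](C(C)C)(C(C)C)C(C)C)C(C)(C)CC[C@@H]1O[Si](C)(C)C(C)(C)C | intermediate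
34 | 2-(3,4-dihydroxyphenyl)-5,7-dihydroxy-6-{[(1S,5S)-5-hydroxy-2,2-dimethyl-6-methylidenecyclohexyl]methyl}-4H-chromen-4-one | C=C1[C@@H](Cc2c(O)cc3oc(-c4ccc(O)c(O)c4)cc(=O)c3c2O)C(C)(C)CC[C@@H]1O | target

## Step count and risk

Total step count: 19. Longest linear sequence: 16 steps (steps 1–8, 10–13 and 16–19); steps 9, 14 and 15 make the two side partners.

**Step 10 (key step).** The vinylogous silyl ester 16 may pass its silyl group to a nucleophile, or the electron-rich ketene 17 may self-condense or acylate the product phenol faster than it adds to 14, because a 3-silyloxy cyclobutenone is an untried partner. The fallback generates the same ketene photochemically at room temperature and low stationary concentration. It sets out from 14 and returns at 21. Butane-2,3-dione is mono-silylated (TBSOTf, Et3N) to 3-(TBSO)but-3-en-2-one F1. Trifluoroacetylation (LiN(SiMe3)2, CF3CO2CH2CF3) gives 5-(TBSO)-1,1,1-trifluorohex-5-ene-2,4-dione F2, and diazo transfer with cleavage of the trifluoroacetyl group (MsN3, Et3N, H2O) gives 3-(TBSO)-1-diazobut-3-en-2-one F3. Irradiation of F3 with 14 (254 nm, ClCH2CH2Cl, rt) triggers Wolff rearrangement to 17, and brief warming to 80 °C completes the cascade through 18–20 to 21.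

**Step 1.** Vinyl transfer to a β-carbon next to a quaternary centre may be slow or poorly enantioselective, and capture of the aluminium enolate may be incomplete, so that protonation on work-up gives ketone without the aminomethyl group. The fallback replaces catalysis by resolution. It sets out from 1 and returns at 4. CH2=CHMgBr with catalytic CuBr·SMe2 (monovalent copper; THF, −78 °C), followed by N,N-dimethylmethyleneiminium iodide, gives the racemic trans Mannich base F4. LiBH(s-Bu)3 gives the racemic amino alcohol F5. Crystallisation with O,O′-di-p-toluoyltartaric acid (used as whichever enantiomer makes the salt of 4 the less soluble) gives the salt F6, from which aqueous NaOH liberates 4.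

**Step 5.** The borane may also attack the exocyclic methylene, or a second hydroboration may follow, because both alkenes are terminal. The fallback changes the order of events so that only one alkene is present. It sets out from 5 and returns at 9. Hydroboration of 5 with 9-borabicyclo[3.3.1]nonane (THF, 60 °C) and NaOH/H2O2 gives 2-[(1R,2S,3S)-3-(TBSO)-2-[(dimethylamino)methyl]-6,6-dimethylcyclohexyl]ethan-1-ol F7. mCPBA gives its N-oxide F8, and Cope elimination in toluene at 100 °C gives 9.

**Step 8.** Oxygen transfer to the acetylide may be incomplete, the ynolate may be silylated on carbon to a silylketene, or the ynol ether may hydrolyse during isolation. The fallback builds the ynolate by ester homologation. It sets out from 10 and returns at 14 through 13. Pinnick oxidation (NaClO2, NaH2PO4, 2-methylbut-2-ene, t-BuOH–H2O) gives 2-Ter-acetic acid F9, and Me3SiCHN2 in MeOH–toluene gives its methyl ester F10. Kowalski homologation (CH2Br2 and lithium 2,2,6,6-tetramethylpiperidide at −78 °C, then LiN(SiMe3)2, then n-BuLi, −78 °C → rt) rearranges the dibromomethyl ketone enolate to 13, and TIPSCl gives 14.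

**Step 16.** Addition to an aldehyde that is deactivated as its phenoxide and flanked by two ortho substituents may stall, and a TIPS group may migrate from the ortho oxygen to the new alkoxide. The fallback forms ring C by palladium catalysis and also bypasses steps 13, 17 and 18. It sets out from 23 and returns at 33. N-Iodosuccinimide (CH2Cl2, −20 °C) iodinates one of the two equivalent ortho positions to give 2-iodo-4-(Ter-methyl)-3,5-bis(TIPSO)phenol F11. Carbonylative Sonogashira coupling with 28 and in-situ amine-mediated closure (PdCl2(PPh3)2, a divalent palladium precatalyst, CO at 1 atm, Et2NH, 40–60 °C) gives 33.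

## Further compounds

F1 | step 10 | 3-(TBSO)but-3-en-2-one | CC(=O)C(=C)O[Si](C)(C)C(C)(C)C
F2 | step 10 | 5-(TBSO)-1,1,1-trifluorohex-5-ene-2,4-dione | C=C(O[Si](C)(C)C(C)(C)C)C(=O)CC(=O)C(F)(F)F
F3 | step 10 | 3-(TBSO)-1-diazobut-3-en-2-one | C=C(O[Si](C)(C)C(C)(C)C)C(=O)C=[N+]=[N-]
F4 | step 1 | racemic trans-2-[(dimethylamino)methyl]-3-ethenyl-4,4-dimethylcyclohexan-1-one (1:1 mixture of 3 and its enantiomer) | CN(C)C[C@@H]1[C@@H](C=C)C(C)(C)CCC1=O.CN(C)C[C@H]1[C@H](C=C)C(C)(C)CCC1=O
F5 | step 1 | racemic amino alcohol (1:1 mixture of 4 and its enantiomer) | CN(C)C[C@@H]1[C@@H](C=C)C(C)(C)CC[C@@H]1O.CN(C)C[C@H]1[C@H](C=C)C(C)(C)CC[C@H]1O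
F6 | step 1 | 1:1 salt of 4 with O,O′-di-p-toluoyltartaric acid (one enantiomer; the SMILES omits the stereocentres of the acid) | CN(C)C[C@@H]1[C@@H](C=C)C(C)(C)CC[C@@H]1O.OC(=O)C(OC(=O)c1ccc(C)cc1)C(OC(=O)c1ccc(C)cc1)C(=O)O
F7 | step 5 | 2-[(1R,2S,3S)-3-(TBSO)-2-[(dimethylamino)methyl]-6,6-dimethylcyclohexyl]ethan-1-ol | CN(C)C[C@@H]1[C@@H](CCO)C(C)(C)CC[C@@H]1O[Si](C)(C)C(C)(C)C
F8 | step 5 | N-oxide of F7 | C[N+](C)([O-])C[C@@H]1[C@@H](CCO)C(C)(C)CC[C@@H]1O[Si](C)(C)C(C)(C)C
F9 | step 8 | 2-Ter-acetic acid | C=C1[C@@H](CC(=O)O)C(C)(C)CC[C@@H]1O[Si](C)(C)C(C)(C)C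
F10 | step 8 | methyl 2-Ter-acetate | C=C1[C@@H](CC(=O)OC)C(C)(C)CC[C@@H]1O[Si](C)(C)C(C)(C)C
F11 | step 16 | 2-iodo-4-(Ter-methyl)-3,5-bis(TIPSO)phenol | C=C1[C@@H](Cc2c(O[Si](C(C)C)(C(C)C)C(C)C)cc(O)c(I)c2O[Si](C(C)C)(C(C)C)C(C)C)C(C)(C)CC[C@@H]1O[Si](C)(C)C(C)(C)C
A1 | alternative 1 | [(2,6-bis{[2-(trimethylsilyl)ethoxy]methoxy}-4-(TIPSO)phenyl)methyl]zinc bromide | Br[Zn]Cc1c(OCOCC[Si](C)(C)C)cc(O[Si](C(C)C)(C(C)C)C(C)C)cc1OCOCC[Si](C)(C)C
A2 | alternative 1 | (3S)-3-[(2,6-bis{[2-(trimethylsilyl)ethoxy]methoxy}-4-(TIPSO)phenyl)methyl]-4,4-dimethyl-2-methylidenecyclohexan-1-one | C=C1[C@@H](Cc2c(OCOCC[Si](C)(C)C)cc(O[Si](C(C)C)(C(C)C)C(C)C)cc2OCOCC[Si](C)(C)C)C(C)(C)CCC1=O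
A3 | alternative 2 | 4-[(2E)-3,7-dimethylocta-2,6-dien-1-yl]-3,5-bis(prop-2-en-1-yloxy)phenol | CC(C)=CCC/C(C)=C/Cc1c(OCC=C)cc(O)cc1OCC=C
A4 | alternative 2 | 4-{[(1S)-2,2-dimethyl-6-methylidenecyclohexyl]methyl}-3,5-bis(prop-2-en-1-yloxy)phenol | C=C1[C@@H](Cc2c(OCC=C)cc(O)cc2OCC=C)C(C)(C)CCC1
A5 | alternative 3 | methyl 6-(3,4-bis{[2-(trimethylsilyl)ethoxy]methoxy}phenyl)-2-methyl-4-oxo-4H-pyran-3-carboxylate | COC(=O)c1c(C)oc(-c2ccc(OCOCC[Si](C)(C)C)c(OCOCC[Si](C)(C)C)c2)cc1=O
A6 | alternative 3 | N-methoxy-N-methyl-3-Ter-propanamide | C=C1[C@@H](CCC(=O)N(C)OC)C(C)(C)CC[C@@H]1O[Si](C)(C)C(C)(C)C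
A7 | alternative 3 | 2-(3,4-bis{[2-(trimethylsilyl)ethoxy]methoxy}phenyl)-5,7-dihydroxy-6-(Ter-methyl)-4H-chromen-4-one | C=C1[C@@H](Cc2c(O)cc3oc(-c4ccc(OCOCC[Si](C)(C)C)c(OCOCC[Si](C)(C)C)c4)cc(=O)c3c2O)C(C)(C)CC[C@@H]1O[Si](C)(C)C(C)(C)C
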